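The earlier runs and the new flask were computed on assumed constants; the scatter is artificial.

Read the green and violet runs for how their curves bend, not for how far they get.

| setting | violet | green | oak | maple |
|---|---|---|---|---|
| E | 0.072 M (fed, over 50 h) | 0.072 M (fed, over 50 h) | 0.072 M | 0.072 M (fed, over 50 h) |
| Q | 0.36 mM | 0.54 mM | 0.72 mM | 0.72 mM |
| temperature | 15 °C | 35 °C | 20 °C | 50 °C |
| remark | run made earlier | run made earlier | everything together at the start |  |
| time |  |  | 8.0 d | 8.0 d |

| run | time / d | G / % | E / % |
|---|---|---|---|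
| violet | 3.00 | 0.4 | 101.6 |
| violet | 5.00 | 0 | 99.2 |
| violet | 8.00 | 0 | 100.2 |
| violet | 10.0 | 0 | 99.0 |
| violet | 15.0 | 0 | 99.9 |
| violet | 25.0 | 3.2 | 97.9 |
| violet | 30.0 | 2.4 | 95.5 |
| green | 0.625 | 0 | 30.3 |
| green | 2.00 | 5.2 | 94.7 |
| green | 4.00 | 14.1 | 85.6 |
| green | 6.00 | 29.2 | 70.3 |
| green | 8.00 | 48.7 | 53.1 |
| green | 10.0 | 64.8 | 34.0 |
| green | 12.0 | 82.3 | 19.6 |

(readings scatter by 1 percentage point)

- amounts and yields of G count J too
- what may be going on: E + L -> D; D <-> Z; Z <-> L + G; L + G <-> J; G -> X; Q -> L
- percentages count the whole charge, also what has not yet gone in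

- the flask that ends with the higher amount of G, in percent of the E charged, or "neither" when 2 percentage points or less lies between them (oak / maple / neither)
- final G, as a percentage of the E charged, in oak
- final G, as a percentage of the E charged, in maple

In green, G gains 34 percentage points from 8.00 d to 12.0 d, about as much as the 35 points from 4.00 d to 8.00 d, although E is falling. So I treat the turnover as zero order in E and take the pace from the catalyst waking out of Q into L. Early on that rate grows in proportion to time, and I call its growth per day the bend. Integrated, it gives: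

share of the charge in G = (time / filling time) squared

filling time = root of (2 / bend)

Now the chain, each line using the last.

Green, read from its readings at 2.00 d and 4.00 d: filling time 10.2 d.

Violet, read from its last two readings: filling time 165 d.

Per Q charged, green bends 175 times as hard as violet.

Oak, with that rise spread evenly over the degrees on a logarithmic scale and the bend scaled for Q: filling time 61.2 d.

Maple, the same way: filling time 1.27 d.

The filling time, the time this parabola would need to reach the whole charge, is what I hold against the 8.0 d allowed. Oak's is longer, which gives G 1.71%. Maple's is shorter than the feed, so I expect maple's G to end close to the whole charge.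

The weak link is violet's bend, which rests on two small readings and carries 25.3% of scatter. Oak lies nearer violet and inherits 18.9%, so oak's figure carries a scatter of about 0.32 points, which is less than the margin.

The forecast names maple, with 2% in oak and 95% in maple, on the ground that “the rate does not fall as E drops”.

The flasks give 1.54% in oak and 99.7% in maple, so maple ends higher, as forecast.

    E + L → D (k = 770 M⁻¹ h⁻¹, Ea = 65.0 kJ mol⁻¹)
    D ⇌ Z (K = 2.90, k = 5.30 h⁻¹, Ea = 88.0 kJ mol⁻¹, ΔH = 7.00 kJ mol⁻¹)
    Z ⇌ L + G (K = 0.210 M, k = 38.0 h⁻¹, Ea = 101 kJ mol⁻¹, ΔH = −35.0 kJ mol⁻¹)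
    L + G ⇌ J (K = 38.0 M⁻¹, k = 8.60 M⁻¹ h⁻¹, Ea = 63.0 kJ mol⁻¹, ΔH = −8.00 kJ mol⁻¹)
    G → X (k = 1.40 × 10⁻⁵ h⁻¹, Ea = 122 kJ mol⁻¹)
    Q → L (k = 0.0540 h⁻¹, Ea = 116 kJ mol⁻¹)
    (constants at 50 °C)

Oak is far from rest: at 80.0 d its G stands at 91.7% with E at 7.97%, past the filling time of 61.2 d, where the parabola no longer applies. Before that it serves oak: at 4.00 d it gives 0.427% against 0.389% in the flask. A neighbouring flask, oak with 0.0029 M of Q, has a reckoned filling time of 30.5 d, which gives 6.88% against its 6.19%. At 8.00 d maple has E at 0%, and by 80.0 d its G slips from 99.7% to 97.3% while X reaches 2.58%.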